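Compound numbers follow the order of first appearance in the steps (1–25); the full list stands after the last step.

## Analysis of the target

Target 25 is a flavonol, a 3-hydroxy-4H-chromen-4-one (rings A and C) with a 3,5-dihydroxy-4-methoxyphenyl ring B at C2. Ring A carries hydroxyls at C5 and C8 and a methoxyl at C7, so C6 is its only C–H. There is no stereocentre, and the whole problem is regiochemical. The sensitive groups are the C5/C8 para-hydroquinone (air oxidation to the quinone, fast in base), the 3-hydroxy-4-pyranone enol, and five free phenols; hot strong acid could also scramble the ring A pattern by pyranone opening and reclosure (Wessely–Moser isomerisation). The difficulty is ring A: it is pentasubstituted, and its four oxygens at C5, C7, C8 and C8a each play a different part (free hydroxyl, methyl ether, free hydroxyl, ring ether), so they must be told apart. The strategy rests on the contiguous carbons C5–C4a–C8a–C8, which carry O, acyl carbon, O, O, exactly the pattern of a 3-alkoxy-4-substituted cyclobutenedione after addition to one carbonyl, while C7(OMe)–C6(H) is a 1-methoxyvinyl unit. Ring expansion of such an adduct gives a para-hydroquinone, so the C5 and C8 hydroxyls are born free and the squarate ester oxygen at C8a is born as a distinct ether.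

## Retrosynthetic reasoning

**25 from 24.** Only the four acetal C–O bonds of the methoxymethyl ethers at C5, C8, C3' and C5' are cut. The oxidation-prone hydroquinone then appears in the final, base-free operation, and the two methyl ethers need no attention.

**24 from 22.** The O1–C2 bond and the C3–O bond are cut, which leads back to the 2'-hydroxychalcone 22. An Algar–Flynn–Oyamada oxidation closes ring C and installs the C3 hydroxyl in one flask through the dihydroflavonol 23. Because 22 has a single free phenol (the C8a oxygen), the closure cannot go to the wrong oxygen.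

**22 from 17 and 21.** The C2=C3 bond is cut as a Claisen–Schmidt condensation between acetophenone 17 and aldehyde 21. This is the convergent point, where a fully built ring A meets a ring B that is bought with its oxygenation in place.

**21 from 18.** No skeletal bond is cut; ester 18 already has the 3,5-dihydroxy-4-methoxy pattern. Only phenol protection (19) and adjustment of the oxidation state (20, then 21) are needed.

**17 from 14.** Again no skeletal bond is cut. The two phenols of 14 are capped (15), the enol ether is unmasked to the acetyl group (16), and the single benzyl ether is removed to free the C8a hydroxyl (17). The order matters: the hydroquinone is protected first because it is air-sensitive, and the enol ether is hydrolysed before hydrogenolysis because hydrogen would saturate it.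

**14 from 7 and 9 (key disconnection).** Ring A is cut at C7–C8 and C5–C6, which removes the two-carbon unit C7–C6 as 1-methoxyvinyllithium 9 and leaves the four-carbon unit C5–C4a–C8a–C8 as cyclobutenedione 7. Cutting here, and not at a ring A C–O bond, means no oxygen has to be introduced onto an existing arene. In the forward direction 9 must add to the carbonyl of 7 that lies next to the benzyloxy carbon (10, then 11), and the adduct must open to ketene 12 and close to dienone 13, which aromatises to 14.

**7 from 2 and 4.** The bond between the cyclobutene carbon (future C4a) and the masked acetyl carbon (future C4) is cut. Dibenzyl squarate 2 is symmetrical, so addition of 4 has no regiochemical question. Rearrangement of the adduct (5, then 6) gives the unsymmetrical dione 7, whose two carbonyls are then electronically different.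

**2 from 1, 4 from 3, 9 from 8.** Squaric acid 1 is esterified, and the two vinyl ethers 3 and 8 are lithiated at the α-carbon. The α-alkoxyvinyl anion serves twice, once as an acetyl anion equivalent and once as the C7–C6 unit that keeps its methoxyl.

## Alternatives that were turned down

**Alternative 1: late O1–C8a bond by anodic oxidation.**
- Disconnection: ring C is opened at O1–C8a, leading to 1-(2,5-dihydroxy-4-methoxyphenyl)-2-(methoxymethoxy)-3-[4-methoxy-3,5-bis(methoxymethoxy)phenyl]propane-1,3-dione A2, in which C8a is still a C–H.
- Forward key step: two-electron oxidation of A2 at a graphite anode gives the acylquinone A3. Its side-chain enol oxygen adds in conjugate fashion to C8a, and tautomerisation returns the hydroquinone level in 5,8-dihydroxy-7-methoxy-3-(methoxymethoxy)-2-[4-methoxy-3,5-bis(methoxymethoxy)phenyl]-4H-chromen-4-one A1.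
- For: ring A needs only three oxygens at the start, the C3 oxygen is present before ring closure, no chemical oxidant is used, and A1 is one acid step from the target. On these points it is stronger than the chosen route, which must carry a differentiated C8a oxygen through several steps and relies on a peroxide oxidation for C3.
- Against: A2 is an ortho-hydroxyaryl 1,3-diketone. Its C5 hydroxyl can close onto the far carbonyl and dehydrate, without any oxidation, to the wrongly oxygenated chromone A4. The cyclised hydroquinone A1 is more electron-rich than A2 and should be oxidised at the same potential, so over-oxidation has to be undone reductively. A3 is also a strong electrophile at C6 and C8a toward the solvent.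
- Comparison: the chosen strategy fixes the C8a oxygen when the ring is made and does not depend on the selectivity of a reactive quinone.

**Alternative 2: ring C closed at C3–C4 by an acyl-anion (benzoin) reaction.**
- Disconnection: C3–C4 is cut, leading to the dialdehyde 3,6-bis(benzyloxy)-2-{1-[3,5-bis(benzyloxy)-4-methoxyphenyl]-2-oxoethoxy}-4-methoxybenzaldehyde A6.
- Forward key step: an N-heterocyclic carbene catalyst with an amine base turns the aryl aldehyde of A6 into an acyl anion equivalent that adds to the aliphatic aldehyde in a six-membered closure. The product is the trans dihydroflavonol A5, which would then be dehydrogenated and debenzylated.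
- For: the step is catalytic and mild, the C3 oxygen is formed at the right place without peroxide, no aurone pathway exists, and the end is neutral hydrogenolysis. As a ring C closure it is at least as good as the chalcone oxidation used here.
- Against: the aliphatic aldehyde of A6 is α-aryl and α-aryloxy, so it enolises, self-condenses and autoxidises readily. The aryl aldehyde is electron-rich and flanked by two ortho oxygens, so it forms the acyl anion equivalent slowly and the catalyst may engage the wrong aldehyde. Above all, A6 needs a ring A salicylaldehyde with the C8a hydroxyl already distinguished from C5 and C8, and then O-alkylation of that doubly ortho-substituted phenol by a secondary benzylic electrophile.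
- Comparison: this alternative leaves the central problem of the target unanswered. The chosen strategy spends its key step on ring A and accepts a conventional ring C closure.

**Alternative 3: ring B built on the chromone by Michael–Claisen annulation.**
- Disconnection: ring B is cut at C1'–C2' and C3'–C4', leading to the enone (E)-1-methoxy-4-[3,5,8-tris(benzyloxy)-7-methoxy-4-oxo-4H-chromen-2-yl]but-3-en-2-one A8 and dimethyl malonate A9.
- Forward key step: under alkoxide, A9 adds to A8 in a Michael reaction, the methoxymethyl ketone condenses onto a malonate ester, and saponification with decarboxylation gives the cyclohexane-1,3-dione enol A7. A7 would still need dehydrogenation to the resorcinol and removal of three benzyl ethers.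
- For: the 3',5'-dihydroxy-4'-methoxy pattern follows from the symmetry of the 2-methoxy-1,3-dione, ring B needs no phenol protection, and ring B could be varied late. In protecting-group economy on ring B it is stronger than the chosen route.
- Against: ring B is the one part of the target that can be bought with its oxygens in place (18). A8 presupposes the complete ring A and ring C with all three of their protected oxygens, so every hard problem has to be solved before the key step. The chromone C2 position is itself a conjugate acceptor, and alkoxide followed by hot saponification threatens to open the pyranone. An extra aromatisation is also needed.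
- Comparison: it is longer and puts the finished chromone at risk. The chosen route buys ring B and builds ring A de novo.

Key step: step 5

## Route

Remark: flavone numbering (O1, C2–C4, C4a, C5–C8, C8a; ring B primed) is used for the atoms of all precursors, and racemic intermediates with a single stereocentre are written without configuration.

Step 1
Reactants: 1 squaric acid
Product: 2 3,4-bis(benzyloxy)cyclobut-3-ene-1,2-dione (dibenzyl squarate)
Conditions: BnOH (excess), toluene, reflux, Dean–Stark
Reagents that add atoms: benzyl alcohol, OCc1ccccc1
Why: Vinylogous Fischer esterification with azeotropic removal of water, the standard preparation of dialkyl squarates; squaric acid is acidic enough to catalyse its own esterification.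

Step 2
Reactants: 3 ethyl vinyl ether
Product: 4 1-ethoxyvinyllithium (THF solution, used at once)
Conditions: t-BuLi (pentane), THF, −78 → 0 °C; recooled to −78 °C
Reagents that add atoms: tert-butyllithium, [Li]C(C)(C)C
Why: α-Lithiation of an alkyl vinyl ether by tert-butyllithium, the standard route to this acetyl anion equivalent; the oxygen directs and acidifies the α-vinylic C–H.

Step 3
Reactants: 2 dibenzyl squarate; 4 1-ethoxyvinyllithium
Product: 7 3-(benzyloxy)-4-(1-ethoxyvinyl)cyclobut-3-ene-1,2-dione, via lithium cyclobutenolate adduct 5 (not isolated), via tertiary trifluoroacetate 6 (not isolated)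
Conditions: THF, −78 °C; (CF3CO)2O, −78 °C; cold aq NaHCO3
Reagents that add atoms: water, O
Why: 1,2-Addition of an organolithium to a dialkyl squarate gives alkoxide 5; O-trifluoroacetylation to 6, ionisation to the benzyloxy-stabilised cyclobutenyl cation and hydrolysis on the buffered quench expel benzyl alcohol and give the 3-alkoxy-4-substituted dione (the known one-pot squarate addition–rearrangement). The low temperature, a slight excess only of anhydride and the bicarbonate quench are chosen to keep the enol ether intact.

Step 4
Reactants: 8 methyl vinyl ether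
Product: 9 1-methoxyvinyllithium (THF solution, used at once)
Conditions: t-BuLi (pentane), THF, −78 → 0 °C; recooled to −78 °C
Reagents that add atoms: tert-butyllithium, [Li]C(C)(C)C
Why: Same α-lithiation of a vinyl ether as in step 2; the methoxyl of this reagent is retained as the C7 methyl ether of the target.

Step 5
Reactants: 7 3-(benzyloxy)-4-(1-ethoxyvinyl)cyclobut-3-ene-1,2-dione; 9 1-methoxyvinyllithium
Product: 14 3-(benzyloxy)-2-(1-ethoxyvinyl)-5-methoxybenzene-1,4-diol, via lithium alkoxide adduct 10 (not isolated), via 4-hydroxycyclobutenone 11 (not isolated), via dienylketene 12 (not isolated), via cyclohexa-2,4-dienone 13 (not isolated)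
Conditions: THF, −78 °C; aq NH4Cl, −78 → 0 °C; then degassed toluene, 80 °C, Ar
Reagents that add atoms: none
Why: This is the addition of an alkenyllithium to a 3-alkoxy-4-substituted cyclobutenedione followed by thermal ring expansion of the 4-alkenyl-4-hydroxycyclobutenone to a hydroquinone, an established squarate benzannulation. Reagent 9 adds 1,2 to the carbonyl next to the benzyloxy-bearing carbon, because the other carbonyl is deactivated as a vinylogous ester by that same benzyloxy group; this forms the C7–C8 bond and gives 10, which is protonated to 11 on quench. On warming, 11 undergoes 4π-conrotatory opening of its C1–C4 bond with the hydroxyl turning outward, which places the methoxyvinyl group cis to the ketene terminus in the (Z)-dienylketene 12. A 6π-disrotatory electrocyclisation of 12 joins the ketene carbon to the vinyl CH2 (the C5–C6 bond) and closes ring A as dienone 13, which tautomerises irreversibly to the aromatic hydroquinone 14. No stereocentre reaches the product, since the carbinol centre of 11 is lost on ring opening. The step needs regioselective carbonyl addition, secured by the vinylogous ester deactivation, and outward rotation of the oxygen substituent, which is the intrinsic torquoselectivity of donor groups in cyclobutene openings. The ketene carbon becomes C5, the ethoxyvinyl-bearing carbon C4a, the benzyloxy carbon C8a and the carbinol carbon C8, so the C8a oxygen emerges as the only benzyl ether. One equivalent of 9 at low temperature and exclusion of air are chosen to limit double addition and oxidation of 14, which is carried on crude.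

Step 6
Reactants: 14 3-(benzyloxy)-2-(1-ethoxyvinyl)-5-methoxybenzene-1,4-diol
Product: 15 3-(benzyloxy)-2-(1-ethoxyvinyl)-5-methoxy-1,4-bis(methoxymethoxy)benzene
Conditions: NaH, MOMCl, DMF, 0 °C → rt, Ar
Reagents that add atoms: chloromethyl methyl ether, COCCl
Why: O-Alkylation of both phenoxides with chloromethyl methyl ether (Williamson-type acetal formation); the enol ether and benzyl ether are stable to base, and capping both hydroxyls removes the oxidation-prone hydroquinone.

Step 7
Reactants: 15 3-(benzyloxy)-2-(1-ethoxyvinyl)-5-methoxy-1,4-bis(methoxymethoxy)benzene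
Product: 16 1-[2-(benzyloxy)-4-methoxy-3,6-bis(methoxymethoxy)phenyl]ethan-1-one
Conditions: 0.1 M aq HCl, THF, 0 °C
Reagents that add atoms: water, O
Why: Acid-catalysed enol ether hydrolysis (C-protonation to an oxocarbenium ion, then hemiketal collapse with loss of ethanol) is far faster than cleavage of aryl methoxymethyl acetals, so brief cold dilute acid should unmask the acetyl group selectively.

Step 8
Reactants: 16 1-[2-(benzyloxy)-4-methoxy-3,6-bis(methoxymethoxy)phenyl]ethan-1-one
Product: 17 1-[2-hydroxy-4-methoxy-3,6-bis(methoxymethoxy)phenyl]ethan-1-one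
Conditions: H2 (1 atm), Pd/C, EtOAc, rt
Reagents that add atoms: none
Why: Hydrogenolysis of the single benzyl aryl ether; the methoxymethyl ethers, the methyl ether and the electron-rich aryl ketone are inert under these neutral conditions, and the freed C8a hydroxyl is stabilised by hydrogen bonding to the acetyl group.

Step 9
Reactants: 18 methyl 3,5-dihydroxy-4-methoxybenzoate
Product: 19 methyl 4-methoxy-3,5-bis(methoxymethoxy)benzoate
Conditions: NaH, MOMCl, DMF, 0 °C → rt
Reagents that add atoms: chloromethyl methyl ether, COCCl
Why: Phenoxide O-alkylation with chloromethyl methyl ether; the same base-stable, acid-labile group as on ring A is used so that one final step removes all four.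

Step 10
Reactants: 19 methyl 4-methoxy-3,5-bis(methoxymethoxy)benzoate
Product: 20 [4-methoxy-3,5-bis(methoxymethoxy)phenyl]methanol
Conditions: LiAlH4, THF, 0 °C; aq NaOH work-up
Reagents that add atoms: none
Why: Hydride reduction of an aryl ester to the benzylic alcohol; acetals and aryl ethers are inert to LiAlH4.

Step 11
Reactants: 20 [4-methoxy-3,5-bis(methoxymethoxy)phenyl]methanol
Product: 21 4-methoxy-3,5-bis(methoxymethoxy)benzaldehyde
Conditions: MnO2, CH2Cl2, rt
Reagents that add atoms: none
Why: Selective heterogeneous oxidation of a benzylic alcohol to the aldehyde by MnO2 under neutral conditions, without over-oxidation and without touching the acetals.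

Step 12
Reactants: 17 1-[2-hydroxy-4-methoxy-3,6-bis(methoxymethoxy)phenyl]ethan-1-one; 21 4-methoxy-3,5-bis(methoxymethoxy)benzaldehyde
Product: 22 (E)-1-[2-hydroxy-4-methoxy-3,6-bis(methoxymethoxy)phenyl]-3-[4-methoxy-3,5-bis(methoxymethoxy)phenyl]prop-2-en-1-one
Conditions: KOH, EtOH/H2O, rt; cold dilute AcOH to pH 6
Reagents that add atoms: none
Why: Claisen–Schmidt condensation (crossed aldol, then E1cB dehydration) of the methyl ketone with a non-enolisable aldehyde; the conjugated E-alkene is the thermodynamic product, and the methoxymethyl ethers are stable to hydroxide.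

Step 13
Reactants: 22 (E)-1-[2-hydroxy-4-methoxy-3,6-bis(methoxymethoxy)phenyl]-3-[4-methoxy-3,5-bis(methoxymethoxy)phenyl]prop-2-en-1-one
Product: 24 3-hydroxy-7-methoxy-5,8-bis(methoxymethoxy)-2-[4-methoxy-3,5-bis(methoxymethoxy)phenyl]-4H-chromen-4-one, via trans-dihydroflavonol 23 (not isolated)
Conditions: 30% H2O2, NaOH, MeOH/H2O, 0 °C → rt; AcOH
Reagents that add atoms: hydrogen peroxide, OO
Why: Algar–Flynn–Oyamada oxidation: the phenoxide closes onto the enone β-carbon (O1–C2) while C3 is hydroxylated by peroxide, giving the trans-dihydroflavonol 23 (both substituents equatorial), which is dehydrogenated in the same alkaline peroxide to the flavonol. Only the C8a oxygen is free, so the ring can close in one direction only, and methoxymethyl-protected 2'-hydroxy-6'-alkoxychalcones are established substrates.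

Step 14
Reactants: 24 3-hydroxy-7-methoxy-5,8-bis(methoxymethoxy)-2-[4-methoxy-3,5-bis(methoxymethoxy)phenyl]-4H-chromen-4-one
Product: 25 3,5,8-trihydroxy-2-(3,5-dihydroxy-4-methoxyphenyl)-7-methoxy-4H-chromen-4-one (CNP0241578.0)
Conditions: HCl (3 M aq), MeOH, 50 °C, Ar
Reagents that add atoms: none
Why: Acid-catalysed transacetalisation of the four aryl methoxymethyl ethers in methanol; the methyl ethers and the flavonol core are stable to these mild conditions, which are well below those needed for pyranone opening, and argon protects the liberated C5/C8 hydroquinone.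

## Compound list

1 | squaric acid (3,4-dihydroxycyclobut-3-ene-1,2-dione) | OC1=C(O)C(=O)C1=O | starting material
2 | 3,4-bis(benzyloxy)cyclobut-3-ene-1,2-dione (dibenzyl squarate) | O=C1C(=O)C(OCc2ccccc2)=C1OCc1ccccc1 | intermediate
3 | ethyl vinyl ether | CCOC=C | starting material
4 | 1-ethoxyvinyllithium | [Li]C(=C)OCC | intermediate
5 | lithium 2,3-bis(benzyloxy)-1-(1-ethoxyvinyl)-4-oxocyclobut-2-en-1-olate (racemic) | [Li]OC1(C(=C)OCC)C(=O)C(OCc2ccccc2)=C1OCc1ccccc1 | intermediate (not isolated)
6 | 2,3-bis(benzyloxy)-1-(1-ethoxyvinyl)-4-oxocyclobut-2-en-1-yl trifluoroacetate (racemic) | CCOC(=C)C1(OC(=O)C(F)(F)F)C(=O)C(OCc2ccccc2)=C1OCc1ccccc1 | intermediate (not isolated)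
7 | 3-(benzyloxy)-4-(1-ethoxyvinyl)cyclobut-3-ene-1,2-dione | CCOC(=C)C1=C(OCc2ccccc2)C(=O)C1=O | intermediate
8 | methyl vinyl ether | COC=C | starting material
9 | 1-methoxyvinyllithium | [Li]C(=C)OC | intermediate
10 | lithium 2-(benzyloxy)-3-(1-ethoxyvinyl)-1-(1-methoxyvinyl)-4-oxocyclobut-2-en-1-olate (racemic) | CCOC(=C)C1=C(OCc2ccccc2)C(O[Li])(C(=C)OC)C1=O | intermediate (not isolated)
11 | 3-(benzyloxy)-2-(1-ethoxyvinyl)-4-hydroxy-4-(1-methoxyvinyl)cyclobut-2-en-1-one (racemic) | CCOC(=C)C1=C(OCc2ccccc2)C(O)(C(=C)OC)C1=O | intermediate (not isolated)
12 | (3Z)-3-(benzyloxy)-2-(1-ethoxyvinyl)-4-hydroxy-5-methoxyhexa-1,3,5-trien-1-one | CCOC(=C)C(=C=O)/C(OCc1ccccc1)=C(O)\C(=C)OC | intermediate (not isolated)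
13 | 3-(benzyloxy)-2-(1-ethoxyvinyl)-4-hydroxy-5-methoxycyclohexa-2,4-dien-1-one | CCOC(=C)C1=C(OCc2ccccc2)C(O)=C(OC)CC1=O | intermediate (not isolated)
14 | 3-(benzyloxy)-2-(1-ethoxyvinyl)-5-methoxybenzene-1,4-diol | CCOC(=C)c1c(O)cc(OC)c(O)c1OCc1ccccc1 | intermediate
15 | 3-(benzyloxy)-2-(1-ethoxyvinyl)-5-methoxy-1,4-bis(methoxymethoxy)benzene | CCOC(=C)c1c(OCOC)cc(OC)c(OCOC)c1OCc1ccccc1 | intermediate
16 | 1-[2-(benzyloxy)-4-methoxy-3,6-bis(methoxymethoxy)phenyl]ethan-1-one | CC(=O)c1c(OCOC)cc(OC)c(OCOC)c1OCc1ccccc1 | intermediate
17 | 1-[2-hydroxy-4-methoxy-3,6-bis(methoxymethoxy)phenyl]ethan-1-one | CC(=O)c1c(O)c(OCOC)c(OC)cc1OCOC | intermediate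
18 | methyl 3,5-dihydroxy-4-methoxybenzoate | COC(=O)c1cc(O)c(OC)c(O)c1 | starting material
19 | methyl 4-methoxy-3,5-bis(methoxymethoxy)benzoate | COC(=O)c1cc(OCOC)c(OC)c(OCOC)c1 | intermediate
20 | [4-methoxy-3,5-bis(methoxymethoxy)phenyl]methanol | OCc1cc(OCOC)c(OC)c(OCOC)c1 | intermediate
21 | 4-methoxy-3,5-bis(methoxymethoxy)benzaldehyde | O=Cc1cc(OCOC)c(OC)c(OCOC)c1 | intermediate
22 | (E)-1-[2-hydroxy-4-methoxy-3,6-bis(methoxymethoxy)phenyl]-3-[4-methoxy-3,5-bis(methoxymethoxy)phenyl]prop-2-en-1-one | COCOc1cc(/C=C/C(=O)c2c(O)c(OCOC)c(OC)cc2OCOC)cc(OCOC)c1OC | intermediate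
23 | trans-3-hydroxy-7-methoxy-5,8-bis(methoxymethoxy)-2-[4-methoxy-3,5-bis(methoxymethoxy)phenyl]chroman-4-one (racemic, drawn as the 2S,3S enantiomer) | COc1cc(OCOC)c2c(c1OCOC)O[C@@H](c1cc(OCOC)c(OC)c(OCOC)c1)[C@H](O)C2=O | intermediate (not isolated)
24 | 3-hydroxy-7-methoxy-5,8-bis(methoxymethoxy)-2-[4-methoxy-3,5-bis(methoxymethoxy)phenyl]-4H-chromen-4-one | COCOc1cc(-c2oc3c(OCOC)c(OC)cc(OCOC)c3c(=O)c2O)cc(OCOC)c1OC | intermediate
25 | 3,5,8-trihydroxy-2-(3,5-dihydroxy-4-methoxyphenyl)-7-methoxy-4H-chromen-4-one | COc1cc(O)c2c(=O)c(O)c(-c3cc(O)c(OC)c(O)c3)oc2c1O | target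

## Step count and least certain steps

Total step count: 14. Longest linear sequence: 9 steps (steps 1, 3, 5, 6, 7, 8, 12, 13, 14, from squaric acid 1 to 25).

**Step 5 (key step).**
- Risk: air oxidation of the very electron-rich free hydroquinone to the quinone during thermolysis and isolation, together with acid-promoted loss of the enol ether on quench. The ring is tetra-donor-substituted and is handled unprotected. Erosion of the carbonyl regioselectivity by the conjugating ethoxyvinyl group is the lesser risk.
- Fallback: it sets out from 7 and 9 and comes back at 15. The alkoxide 10 is not protonated but O-alkylated in the cold with chloromethyl methyl ether (THF/DMPU) to give 3-(benzyloxy)-2-(1-ethoxyvinyl)-4-(methoxymethoxy)-4-(1-methoxyvinyl)cyclobut-2-en-1-one F1. Thermolysis of this ether in toluene follows the same opening and electrocyclisation but ends at the mono-protected 3-(benzyloxy)-2-(1-ethoxyvinyl)-5-methoxy-4-(methoxymethoxy)phenol F2, so that no free hydroquinone and no aqueous acidic quench occur. NaH and chloromethyl methyl ether then convert F2 into 15.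

**Step 3.**
- Risk: C-trifluoroacetylation or hydrolysis of the nucleophilic enol ether during the anhydride-induced rearrangement and its quench, since trifluoroacetic acid is released next to a 1,1-disubstituted vinyl ether.
- Fallback: it sets out from 1 and comes back at 7. Squaric acid 1 is converted with oxalyl chloride and catalytic DMF into 3,4-dichlorocyclobut-3-ene-1,2-dione F3. One equivalent of benzyl alcohol gives 3-(benzyloxy)-4-chlorocyclobut-3-ene-1,2-dione F4. A Stille coupling of F4 with commercial tributyl(1-ethoxyvinyl)stannane (PdCl2(PhCN)2, tri(2-furyl)phosphine, CuI, DMF, rt) installs the ethoxyvinyl group under neutral conditions and gives 7.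

**Step 7.**
- Risk: partial cleavage of the C5 methoxymethyl ether alongside the enol ether, because the newly formed ortho ketone assists loss of that acetal by chelation.
- Fallback: it sets out from 14 and comes back at 16, with the order of events changed. Crude 14 is hydrolysed with dilute aqueous HCl in THF while no acetal is present, giving 1-[2-(benzyloxy)-3,6-dihydroxy-4-methoxyphenyl]ethan-1-one F5, an acyl hydroquinone that is less prone to oxidation than 14. Both hydroxyls of F5 are then protected with NaH and chloromethyl methyl ether to give 16.

**Step 13.**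
- Risk: diversion of the oxidative cyclisation to the aurone by attack at the α-carbon. The C5 substituent ortho to the carbonyl (the 6'-position of the chalcone) twists the enone and is known to favour this pathway.
- Fallback: it sets out from 22 and comes back at 24.
  - 22 is cyclised with NaOAc in refluxing EtOH to the flavanone 7-methoxy-5,8-bis(methoxymethoxy)-2-[4-methoxy-3,5-bis(methoxymethoxy)phenyl]chroman-4-one F6.
  - F6 is dehydrogenated with iodine in pyridine at 90 °C to the flavone 7-methoxy-5,8-bis(methoxymethoxy)-2-[4-methoxy-3,5-bis(methoxymethoxy)phenyl]-4H-chromen-4-one F7.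
  - F7 is epoxidised with dimethyldioxirane in acetone/CH2Cl2 at 0 °C to the 2,3-epoxyflavanone F8, which opens and tautomerises to 24 on brief contact with catalytic p-toluenesulfonic acid.

**Step 14.**
- Risk: oxidation of the liberated C5/C8 hydroquinone to the quinone during acetal cleavage and purification, since the free pentaphenol cannot be chromatographed without exposure to air.
- Fallback: it sets out from 24 and comes back at 25. After acetal cleavage under argon, the crude product is acetylated in the same flask (acetic anhydride, pyridine) to the stable 3,5,8-triacetoxy-2-(3,5-diacetoxy-4-methoxyphenyl)-7-methoxy-4H-chromen-4-one F9, which is purified by crystallisation. Degassed methanolic HCl at room temperature then removes the five acetates and delivers 25 by precipitation, without chromatography.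

## Further compounds

F1 | step 5 | 3-(benzyloxy)-2-(1-ethoxyvinyl)-4-(methoxymethoxy)-4-(1-methoxyvinyl)cyclobut-2-en-1-one (racemic) | CCOC(=C)C1=C(OCc2ccccc2)C(OCOC)(C(=C)OC)C1=O
F2 | step 5 | 3-(benzyloxy)-2-(1-ethoxyvinyl)-5-methoxy-4-(methoxymethoxy)phenol | CCOC(=C)c1c(O)cc(OC)c(OCOC)c1OCc1ccccc1
F3 | step 3 | 3,4-dichlorocyclobut-3-ene-1,2-dione | ClC1=C(Cl)C(=O)C1=O
F4 | step 3 | 3-(benzyloxy)-4-chlorocyclobut-3-ene-1,2-dione | ClC1=C(OCc2ccccc2)C(=O)C1=O
F5 | step 7 | 1-[2-(benzyloxy)-3,6-dihydroxy-4-methoxyphenyl]ethan-1-one | CC(=O)c1c(O)cc(OC)c(O)c1OCc1ccccc1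
F6 | step 13 | 7-methoxy-5,8-bis(methoxymethoxy)-2-[4-methoxy-3,5-bis(methoxymethoxy)phenyl]chroman-4-one (racemic) | COc1cc(OCOC)c2c(c1OCOC)OC(c1cc(OCOC)c(OC)c(OCOC)c1)CC2=O
F7 | step 13 | 7-methoxy-5,8-bis(methoxymethoxy)-2-[4-methoxy-3,5-bis(methoxymethoxy)phenyl]-4H-chromen-4-one | COCOc1cc(-c2cc(=O)c3c(OCOC)cc(OC)c(OCOC)c3o2)cc(OCOC)c1OC
F8 | step 13 | 7-methoxy-5,8-bis(methoxymethoxy)-2-[4-methoxy-3,5-bis(methoxymethoxy)phenyl]-2,3-epoxychroman-4-one (racemic, cis-fused epoxide) | COc1cc(OCOC)c2c(c1OCOC)OC1(c3cc(OCOC)c(OC)c(OCOC)c3)OC1C2=O
F9 | step 14 | 3,5,8-triacetoxy-2-(3,5-diacetoxy-4-methoxyphenyl)-7-methoxy-4H-chromen-4-one | COc1cc(OC(C)=O)c2c(=O)c(OC(C)=O)c(-c3cc(OC(C)=O)c(OC)c(OC(C)=O)c3)oc2c1OC(C)=O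
A1 | alternative 1 | 5,8-dihydroxy-7-methoxy-3-(methoxymethoxy)-2-[4-methoxy-3,5-bis(methoxymethoxy)phenyl]-4H-chromen-4-one | COc1cc(O)c2c(=O)c(OCOC)c(-c3cc(OCOC)c(OC)c(OCOC)c3)oc2c1O
A2 | alternative 1 | 1-(2,5-dihydroxy-4-methoxyphenyl)-2-(methoxymethoxy)-3-[4-methoxy-3,5-bis(methoxymethoxy)phenyl]propane-1,3-dione (racemic) | COc1cc(O)c(cc1O)C(=O)C(OCOC)C(=O)c1cc(OCOC)c(OC)c(OCOC)c1
A3 | alternative 1 | 2-{2-(methoxymethoxy)-3-[4-methoxy-3,5-bis(methoxymethoxy)phenyl]-3-oxopropanoyl}-5-methoxycyclohexa-2,5-diene-1,4-dione (racemic) | COC1=CC(=O)C(=CC1=O)C(=O)C(OCOC)C(=O)c1cc(OCOC)c(OC)c(OCOC)c1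
A4 | alternative 1 | 6-hydroxy-7-methoxy-3-(methoxymethoxy)-2-[4-methoxy-3,5-bis(methoxymethoxy)phenyl]-4H-chromen-4-one | COc1cc2oc(-c3cc(OCOC)c(OC)c(OCOC)c3)c(OCOC)c(=O)c2cc1O
A5 | alternative 2 | trans-5,8-bis(benzyloxy)-2-[3,5-bis(benzyloxy)-4-methoxyphenyl]-3-hydroxy-7-methoxychroman-4-one (racemic, drawn as one enantiomer) | COc1cc(OCc2ccccc2)c2c(c1OCc1ccccc1)O[C@@H](c1cc(OCc3ccccc3)c(OC)c(OCc3ccccc3)c1)[C@H](O)C2=O
A6 | alternative 2 | 3,6-bis(benzyloxy)-2-{1-[3,5-bis(benzyloxy)-4-methoxyphenyl]-2-oxoethoxy}-4-methoxybenzaldehyde (racemic) | COc1cc(OCc2ccccc2)c(C=O)c(OC(C=O)c2cc(OCc3ccccc3)c(OC)c(OCc3ccccc3)c2)c1OCc1ccccc1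
A7 | alternative 3 | 3-hydroxy-2-methoxy-5-[3,5,8-tris(benzyloxy)-7-methoxy-4-oxo-4H-chromen-2-yl]cyclohex-2-en-1-one (racemic, drawn as one enantiomer) | COC1=C(O)C[C@@H](CC1=O)c1oc2c(OCc3ccccc3)c(OC)cc(OCc3ccccc3)c2c(=O)c1OCc1ccccc1
A8 | alternative 3 | (E)-1-methoxy-4-[3,5,8-tris(benzyloxy)-7-methoxy-4-oxo-4H-chromen-2-yl]but-3-en-2-one | COCC(=O)/C=C/c1oc2c(OCc3ccccc3)c(OC)cc(OCc3ccccc3)c2c(=O)c1OCc1ccccc1
A9 | alternative 3 | dimethyl malonate | COC(=O)CC(=O)OC
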